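The route rests on cutting the O4'–C(Me)2 bond of pyran ring D. The key step exploits the C3'/C4' catechol of ring B with its C5' prenyl chain ortho to O4': anodic two-electron oxidation gives the ortho-quinone, which tautomerises to the vinyl quinone methide and closes ring D by oxa-6π electrocyclisation in one operation. The precursor is the 5'-prenyl-3',4'-dihydroxy isoflavonoid with free 7-OH, assembled by Suzuki coupling of a 3-iodochromone with a prenylated catechol boronate. It is electrolysed at the chromone level, where C3 bears no hydrogen that the quinone could abstract. C3 is then set (R) by transfer hydrogenation with dynamic kinetic resolution and reoxidation.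

Key step: step 14

Remark on the chemistry: ring D is closed on the 2,3-unsaturated (chromone) form of the precursor, which has the same skeleton. In a chromanone the ortho-quinone would make C3–H (para to C4'=O, alpha to C4=O) exchangeable through a para-quinone methide, so the C3 centre is created only after ring D exists.

Assumption: RuCl[(R,R)-TsDPEN](p-cymene) is taken to deliver hydride with the facial sense established for benzo-fused cyclic aryl ketones, giving the (4R) alcohol and, through the cis relationship, (3R). Locants follow isoflavonoid numbering: rings A and C are the chromanone, ring B the 3-aryl group with primed atoms, ring D the pyran.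

Step 1
Reactants: 1 2',4'-dihydroxy-6'-methoxyacetophenone
Product: 2 1-[2-hydroxy-6-methoxy-4-(methoxymethoxy)phenyl]ethan-1-one
Conditions: MOMCl (1.1 equiv), i-Pr2NEt, CH2Cl2, 0 °C to rt
Reagents that add atoms: chloromethyl methyl ether, COCCl
Why: Selective O-alkylation of the free 4'-OH (the 2'-OH is tied up in a hydrogen bond to the acetyl group); an acetal is used because a silyl ether on this para-acyl phenol would not withstand the amide acetal of step 2.

Step 2
Reactants: 2 1-[2-hydroxy-6-methoxy-4-(methoxymethoxy)phenyl]ethan-1-one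
Product: 3 (E)-3-(dimethylamino)-1-[2-hydroxy-6-methoxy-4-(methoxymethoxy)phenyl]prop-2-en-1-one
Conditions: DMF-DMA, toluene, 95 °C
Reagents that add atoms: N,N-dimethylformamide dimethyl acetal, COC(OC)N(C)C
Why: Enaminone formation by condensation of the methyl ketone with the amide acetal, which supplies the future C2 of the chromone; the MOM ether is stable to this basic medium.

Step 3
Reactants: 3 (E)-3-(dimethylamino)-1-[2-hydroxy-6-methoxy-4-(methoxymethoxy)phenyl]prop-2-en-1-one
Product: 4 3-iodo-5-methoxy-7-(methoxymethoxy)-4H-chromen-4-one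
Conditions: I2, pyridine, CHCl3, rt
Reagents that add atoms: iodine, II
Why: Iodocyclisation of an ortho-hydroxyaryl enaminone (iodination at the enaminone alpha carbon, 6-endo attack of the phenol on the iminium carbon, loss of dimethylamine) is the standard entry to 3-iodochromones.

Step 4
Reactants: 4 3-iodo-5-methoxy-7-(methoxymethoxy)-4H-chromen-4-one
Product: 5 7-hydroxy-3-iodo-5-methoxy-4H-chromen-4-one
Conditions: 3 M HCl, MeOH, 55 °C
Reagents that add atoms: none
Why: Acid-catalysed acetal methanolysis removes the MOM group while iodochromone and aryl methyl ether are acid-stable; the only acidic step of the route is placed here, before any prenyl group is present.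

Step 5
Reactants: 5 7-hydroxy-3-iodo-5-methoxy-4H-chromen-4-one
Product: 6 3-iodo-5-methoxy-7-[(triisopropylsilyl)oxy]-4H-chromen-4-one
Conditions: TIPSCl, imidazole, DMF, rt
Reagents that add atoms: triisopropylsilyl chloride, CC(C)[Si](Cl)(C(C)C)C(C)C
Why: Imidazole-promoted silylation of the acidic 7-OH, which as a phenoxide would deactivate the iodochromone in the cross-coupling; the bulky TIPS ether is chosen to survive the aqueous phosphate of step 12.

Step 6
Reactants: 7 5-bromosalicylaldehyde; 8 3-chloro-3-methylbut-1-yne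
Product: 9 5-bromo-2-[(2-methylbut-3-yn-2-yl)oxy]benzaldehyde
Conditions: DBU, CuCl2·2H2O (1 mol %), MeCN, 0 °C to rt
Reagents that add atoms: none
Why: Copper-catalysed O-propargylation of a phenol with a tertiary propargylic chloride (copper-assisted ionisation, attack of the phenoxide at the tertiary carbon), which works on hydrogen-bonded electron-poor phenols and leaves aldehyde and aryl bromide alone.

Step 7
Reactants: 9 5-bromo-2-[(2-methylbut-3-yn-2-yl)oxy]benzaldehyde
Product: 10 5-bromo-2-[(2-methylbut-3-en-2-yl)oxy]benzaldehyde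
Conditions: H2 (1 atm), Pd/CaCO3 poisoned with Pb(OAc)2 (Lindlar catalyst), quinoline, EtOAc, rt
Reagents that add atoms: none
Why: Lindlar semi-hydrogenation stops at the terminal alkene, and the poisoned palladium does not touch the aryl bromide or the aldehyde.

Step 8
Reactants: 10 5-bromo-2-[(2-methylbut-3-en-2-yl)oxy]benzaldehyde
Product: 12 5-bromo-2-hydroxy-3-(3-methylbut-2-en-1-yl)benzaldehyde, via ortho-dienone 11 (not isolated)
Conditions: PhNEt2, 150 °C
Reagents that add atoms: none
Why: Aromatic Claisen rearrangement of the 1,1-dimethylallyl ether goes by [3,3] shift to the only free ortho carbon (the para position carries bromine), inverting the allyl unit to the prenyl group, and dienone 11 then tautomerises to the phenol.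

Step 9
Reactants: 12 5-bromo-2-hydroxy-3-(3-methylbut-2-en-1-yl)benzaldehyde
Product: 14 5-bromo-3-(3-methylbut-2-en-1-yl)benzene-1,2-diol, via aryl formate 13 (not isolated)
Conditions: 30% H2O2, NaOH (1 equiv), THF/H2O, 0 °C to rt; NH4Cl work-up under argon
Reagents that add atoms: hydrogen peroxide, OO
Why: Dakin oxidation of the ortho-hydroxybenzaldehyde (hydroperoxide addition, aryl migration to oxygen, hydrolysis of formate 13) gives the catechol, and nucleophilic alkaline peroxide does not epoxidise the electron-rich prenyl alkene.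

Step 10
Reactants: 14 5-bromo-3-(3-methylbut-2-en-1-yl)benzene-1,2-diol
Product: 15 1-bromo-3,4-bis[(tert-butyldimethylsilyl)oxy]-5-(3-methylbut-2-en-1-yl)benzene
Conditions: TBSCl (2.5 equiv), imidazole, DMAP (cat.), DMF, rt to 40 °C
Reagents that add atoms: tert-butyldimethylsilyl chloride, CC(C)(C)[Si](C)(C)Cl
Why: Imidazole-promoted silylation caps the air-sensitive catechol at once, with silyl ethers chosen because fluoride later removes them without acid that could cyclise the prenyl group onto O4'.

Step 11
Reactants: 15 1-bromo-3,4-bis[(tert-butyldimethylsilyl)oxy]-5-(3-methylbut-2-en-1-yl)benzene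
Product: 16 2-{3,4-bis[(tert-butyldimethylsilyl)oxy]-5-(3-methylbut-2-en-1-yl)phenyl}-4,4,5,5-tetramethyl-1,3,2-dioxaborolane
Conditions: B2pin2, Pd(dppf)Cl2 (3 mol %), KOAc, 1,4-dioxane, 85 °C
Reagents that add atoms: bis(pinacolato)diboron, CC1(C)OB(OC1(C)C)B1OC(C)(C)C(C)(C)O1
Why: Miyaura borylation (insertion of zerovalent palladium into the C–Br bond, acetate-assisted transmetalation with the diboron) uses a base too weak to cleave the silyl ethers and leaves the prenyl alkene untouched.

Step 12
Reactants: 6 3-iodo-5-methoxy-7-[(triisopropylsilyl)oxy]-4H-chromen-4-one; 16 2-{3,4-bis[(tert-butyldimethylsilyl)oxy]-5-(3-methylbut-2-en-1-yl)phenyl}-4,4,5,5-tetramethyl-1,3,2-dioxaborolane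
Product: 17 3-{3,4-bis[(tert-butyldimethylsilyl)oxy]-5-(3-methylbut-2-en-1-yl)phenyl}-5-methoxy-7-[(triisopropylsilyl)oxy]-4H-chromen-4-one
Conditions: Pd(dppf)Cl2 (5 mol %), K3PO4, 1,4-dioxane/H2O (10:1), 60 °C
Reagents that add atoms: none
Why: Suzuki–Miyaura coupling of a 3-iodochromone, whose activated C3–I bond adds zerovalent palladium at moderate temperature, is the standard isoflavone construction and forms the C3–C1' bond.

Step 13
Reactants: 17 3-{3,4-bis[(tert-butyldimethylsilyl)oxy]-5-(3-methylbut-2-en-1-yl)phenyl}-5-methoxy-7-[(triisopropylsilyl)oxy]-4H-chromen-4-one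
Product: 18 3-[3,4-dihydroxy-5-(3-methylbut-2-en-1-yl)phenyl]-7-hydroxy-5-methoxy-4H-chromen-4-one
Conditions: TBAF (3.3 equiv), AcOH (3.5 equiv), THF, 0 °C to rt, argon
Reagents that add atoms: none
Why: Fluoride cleavage of the three aryl silyl ethers, buffered with acetic acid so that the freed catechol stays protonated and air-stable; no stereocentre is present at this stage.

Step 14
Reactants: 18 3-[3,4-dihydroxy-5-(3-methylbut-2-en-1-yl)phenyl]-7-hydroxy-5-methoxy-4H-chromen-4-one
Product: 21 7-hydroxy-3-(8-hydroxy-2,2-dimethyl-2H-chromen-6-yl)-5-methoxy-4H-chromen-4-one, via ortho-quinone 19 (not isolated), via quinone methide 20 (not isolated)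
Conditions: undivided cell, graphite anode at controlled potential (first anodic wave of the catechol, about +0.5 V vs Ag/AgCl), Pt cathode, Bu4NBF4 (0.1 M), 2,6-lutidine (2 equiv), MeCN/HFIP (9:1), rt, argon, about 2.1 F/mol
Reagents that add atoms: none
Why: Proposed new method: anodic two-electron, two-proton oxidation of the ring B catechol, expected to be the most easily oxidised group, gives ortho-quinone 19, and the lutidine buffer then moves a proton from the doubly activated C5' prenyl CH2 to O3' to give quinone methide 20 with the O4'=C4'–C5'=CH–CH=CMe2 oxatriene. This closes by thermal disrotatory oxa-6π electrocyclisation, forming the O4'–CMe2 bond and the six-membered pyran ring D and restoring the aromaticity of ring B with the C3' hydroxyl as the chromene 8-OH. The closest known reactions are the DDQ-mediated dehydrogenative cyclisation of ortho-prenyl phenols and the base-induced isomerisation of prenyl quinones to chromenols, both through the same kind of quinone methide, and anodic catechol to ortho-quinone oxidation is itself classical. No stereocentre is formed. The selectivities needed are oxidation of the catechol alone, closure through O4', and proton loss only at the prenyl group: the first is set by the controlled potential (7-hydroxychromone and product mono-phenol should oxidise well above it), the second by O4' being the only oxygen ortho to the prenyl chain, and the third by the sp2 C3 of the chromone, which offers the quinone no competing acidic hydrogen. Lutidinium is reduced to hydrogen at the cathode, so no strong base or acid builds up.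

Step 15
Reactants: 21 7-hydroxy-3-(8-hydroxy-2,2-dimethyl-2H-chromen-6-yl)-5-methoxy-4H-chromen-4-one
Product: 22 3-{2,2-dimethyl-8-[(triisopropylsilyl)oxy]-2H-chromen-6-yl}-5-methoxy-7-[(triisopropylsilyl)oxy]-4H-chromen-4-one
Conditions: TIPSCl (2.6 equiv), imidazole, DMAP (cat.), DMF, 40 °C
Reagents that add atoms: triisopropylsilyl chloride, CC(C)[Si](Cl)(C(C)C)C(C)C
Why: Imidazole-promoted silylation of both phenols is needed because a free 7-OH would turn the C4 carbonyl into an unreactive vinylogous acid in step 16 and free phenols would be oxidised by the periodinane of step 17.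

Step 16
Reactants: 22 3-{2,2-dimethyl-8-[(triisopropylsilyl)oxy]-2H-chromen-6-yl}-5-methoxy-7-[(triisopropylsilyl)oxy]-4H-chromen-4-one
Product: 24 (3R,4R)-3-{2,2-dimethyl-8-[(triisopropylsilyl)oxy]-2H-chromen-6-yl}-5-methoxy-7-[(triisopropylsilyl)oxy]chroman-4-ol, via racemic chromanone 23 (not isolated)
Conditions: RuCl[(R,R)-TsDPEN](p-cymene) (5 mol %), HCO2H/Et3N (1:2), EtOAc, 40 °C
Reagents that add atoms: none
Why: Noyori–Ikariya asymmetric transfer hydrogenation with dynamic kinetic resolution: the ruthenium hydride first reduces the polarised chromone C2=C3 bond to racemic 23, whose C3 epimerises fast in the amine-rich medium, and the (R,R) catalyst then reduces only the (3R) ketone from the face opposite the C3 aryl group, so that C4 (R) is set by the catalyst and C3 (R) by the resolution (cis alcohol), while the unpolarised chromene alkene is not reduced and the excess amine keeps the electron-rich benzylic alcohol from ionising.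

Step 17
Reactants: 24 (3R,4R)-3-{2,2-dimethyl-8-[(triisopropylsilyl)oxy]-2H-chromen-6-yl}-5-methoxy-7-[(triisopropylsilyl)oxy]chroman-4-ol
Product: 25 (R)-3-{2,2-dimethyl-8-[(triisopropylsilyl)oxy]-2H-chromen-6-yl}-5-methoxy-7-[(triisopropylsilyl)oxy]chroman-4-one
Conditions: Dess–Martin periodinane, pyridine, CH2Cl2, 0 °C
Reagents that add atoms: none
Why: Dess–Martin oxidation under pyridine buffering removes the C4 centre without any base able to enolise the new ketone, so C3 stays (R) (the priorities at C3 do not change), and the silyl-masked phenols and the chromene are inert to the periodinane.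

Step 18
Reactants: 25 (R)-3-{2,2-dimethyl-8-[(triisopropylsilyl)oxy]-2H-chromen-6-yl}-5-methoxy-7-[(triisopropylsilyl)oxy]chroman-4-one
Product: 26 (R)-7-hydroxy-3-(8-hydroxy-2,2-dimethyl-2H-chromen-6-yl)-5-methoxychroman-4-one (CNP0113665.2)
Conditions: TBAF (2.2 equiv), AcOH (2.5 equiv), THF, 0 °C to rt
Reagents that add atoms: none
Why: Fluoride desilylation buffered with acetic acid cleaves both aryl silyl ethers in a weakly acidic medium, so the enolisable C3–H is not epimerised and the chromene is unaffected.

Compound list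
1 | 2',4'-dihydroxy-6'-methoxyacetophenone | CC(=O)c1c(O)cc(O)cc1OC | starting material
2 | 1-[2-hydroxy-6-methoxy-4-(methoxymethoxy)phenyl]ethan-1-one | CC(=O)c1c(O)cc(OCOC)cc1OC | intermediate
3 | (E)-3-(dimethylamino)-1-[2-hydroxy-6-methoxy-4-(methoxymethoxy)phenyl]prop-2-en-1-one | CN(C)/C=C/C(=O)c1c(O)cc(OCOC)cc1OC | intermediate
4 | 3-iodo-5-methoxy-7-(methoxymethoxy)-4H-chromen-4-one | COCOc1cc(OC)c2c(c1)occ(I)c2=O | intermediate
5 | 7-hydroxy-3-iodo-5-methoxy-4H-chromen-4-one | COc1cc(O)cc2occ(I)c(=O)c12 | intermediate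
6 | 3-iodo-5-methoxy-7-[(triisopropylsilyl)oxy]-4H-chromen-4-one | COc1cc(O[Si](C(C)C)(C(C)C)C(C)C)cc2occ(I)c(=O)c12 | intermediate
7 | 5-bromosalicylaldehyde | O=Cc1cc(Br)ccc1O | starting material
8 | 3-chloro-3-methylbut-1-yne | CC(C)(Cl)C#C | starting material
9 | 5-bromo-2-[(2-methylbut-3-yn-2-yl)oxy]benzaldehyde | C#CC(C)(C)Oc1ccc(Br)cc1C=O | intermediate
10 | 5-bromo-2-[(2-methylbut-3-en-2-yl)oxy]benzaldehyde | C=CC(C)(C)Oc1ccc(Br)cc1C=O | intermediate
11 | 3-bromo-5-(3-methylbut-2-en-1-yl)-6-oxocyclohexa-1,3-diene-1-carbaldehyde (racemic ortho-dienone) | O=CC1=CC(Br)=CC(CC=C(C)C)C1=O | intermediate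
12 | 5-bromo-2-hydroxy-3-(3-methylbut-2-en-1-yl)benzaldehyde | CC(C)=CCc1cc(Br)cc(C=O)c1O | intermediate
13 | 5-bromo-2-hydroxy-3-(3-methylbut-2-en-1-yl)phenyl formate | CC(C)=CCc1cc(Br)cc(OC=O)c1O | intermediate
14 | 5-bromo-3-(3-methylbut-2-en-1-yl)benzene-1,2-diol | CC(C)=CCc1cc(Br)cc(O)c1O | intermediate
15 | 1-bromo-3,4-bis[(tert-butyldimethylsilyl)oxy]-5-(3-methylbut-2-en-1-yl)benzene | CC(C)=CCc1cc(Br)cc(O[Si](C)(C)C(C)(C)C)c1O[Si](C)(C)C(C)(C)C | intermediate
16 | 2-{3,4-bis[(tert-butyldimethylsilyl)oxy]-5-(3-methylbut-2-en-1-yl)phenyl}-4,4,5,5-tetramethyl-1,3,2-dioxaborolane | CC(C)=CCc1cc(B2OC(C)(C)C(C)(C)O2)cc(O[Si](C)(C)C(C)(C)C)c1O[Si](C)(C)C(C)(C)C | intermediate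
17 | 3-{3,4-bis[(tert-butyldimethylsilyl)oxy]-5-(3-methylbut-2-en-1-yl)phenyl}-5-methoxy-7-[(triisopropylsilyl)oxy]-4H-chromen-4-one | COc1cc(O[Si](C(C)C)(C(C)C)C(C)C)cc2occ(-c3cc(CC=C(C)C)c(O[Si](C)(C)C(C)(C)C)c(O[Si](C)(C)C(C)(C)C)c3)c(=O)c12 | intermediate
18 | 3-[3,4-dihydroxy-5-(3-methylbut-2-en-1-yl)phenyl]-7-hydroxy-5-methoxy-4H-chromen-4-one | COc1cc(O)cc2occ(-c3cc(CC=C(C)C)c(O)c(O)c3)c(=O)c12 | intermediate
19 | 5-(7-hydroxy-5-methoxy-4-oxo-4H-chromen-3-yl)-3-(3-methylbut-2-en-1-yl)cyclohexa-3,5-diene-1,2-dione (ortho-quinone) | COc1cc(O)cc2occ(C3=CC(=O)C(=O)C(CC=C(C)C)=C3)c(=O)c12 | intermediate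
20 | 2-hydroxy-4-(7-hydroxy-5-methoxy-4-oxo-4H-chromen-3-yl)-6-(3-methylbut-2-en-1-ylidene)cyclohexa-2,4-dien-1-one (quinone methide) | COc1cc(O)cc2occ(C3=CC(=CC=C(C)C)C(=O)C(O)=C3)c(=O)c12 | intermediate
21 | 7-hydroxy-3-(8-hydroxy-2,2-dimethyl-2H-chromen-6-yl)-5-methoxy-4H-chromen-4-one | COc1cc(O)cc2occ(-c3cc(O)c4OC(C)(C)C=Cc4c3)c(=O)c12 | intermediate
22 | 3-{2,2-dimethyl-8-[(triisopropylsilyl)oxy]-2H-chromen-6-yl}-5-methoxy-7-[(triisopropylsilyl)oxy]-4H-chromen-4-one | COc1cc(O[Si](C(C)C)(C(C)C)C(C)C)cc2occ(-c3cc(O[Si](C(C)C)(C(C)C)C(C)C)c4OC(C)(C)C=Cc4c3)c(=O)c12 | intermediate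
23 | racemic 3-{2,2-dimethyl-8-[(triisopropylsilyl)oxy]-2H-chromen-6-yl}-5-methoxy-7-[(triisopropylsilyl)oxy]chroman-4-one | COc1cc(O[Si](C(C)C)(C(C)C)C(C)C)cc2OCC(c3cc(O[Si](C(C)C)(C(C)C)C(C)C)c4OC(C)(C)C=Cc4c3)C(=O)c12 | intermediate
24 | (3R,4R)-3-{2,2-dimethyl-8-[(triisopropylsilyl)oxy]-2H-chromen-6-yl}-5-methoxy-7-[(triisopropylsilyl)oxy]chroman-4-ol | COc1cc(O[Si](C(C)C)(C(C)C)C(C)C)cc2c1[C@H](O)[C@H](c1cc(O[Si](C(C)C)(C(C)C)C(C)C)c3c(c1)C=CC(C)(C)O3)CO2 | intermediate
25 | (R)-3-{2,2-dimethyl-8-[(triisopropylsilyl)oxy]-2H-chromen-6-yl}-5-methoxy-7-[(triisopropylsilyl)oxy]chroman-4-one | COc1cc(O[Si](C(C)C)(C(C)C)C(C)C)cc2c1C(=O)[C@H](c1cc(O[Si](C(C)C)(C(C)C)C(C)C)c3c(c1)C=CC(C)(C)O3)CO2 | intermediate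
26 | (R)-7-hydroxy-3-(8-hydroxy-2,2-dimethyl-2H-chromen-6-yl)-5-methoxychroman-4-one (CNP0113665.2) | COc1cc(O)cc2c1C(=O)[C@H](c1cc(O)c3c(c1)C=CC(C)(C)O3)CO2 | target

Total step count: 18 (steps 1–5 for the ring A partner, steps 6–11 for the ring B partner, steps 12–18 after convergence).
Longest linear sequence: 13 steps (from 7 through steps 6–11 and 12–18 to 26).

Steps most likely to fail

Step 14 (the new anodic method). What may go wrong: the ortho-quinone may be consumed by conjugate addition of unoxidised catechol or of the product phenol before the proton shift, leading to oligomers at the electrode, or the product may be over-oxidised if the potential drifts. Fallback, using known selenium chemistry that never oxidises ring B: it sets out from 18. N-(Phenylselanyl)phthalimide with catalytic camphorsulfonic acid in CH2Cl2 at −40 to 0 °C should form the seleniranium ion of the prenyl alkene, which O4' opens at the tertiary carbon (6-endo) to give racemic 7-hydroxy-3-[8-hydroxy-2,2-dimethyl-3-(phenylselanyl)chroman-6-yl]-5-methoxy-4H-chromen-4-one F1. H2O2 with pyridine in THF at 0 °C to rt should oxidise it to the corresponding selenoxide F2, which eliminates syn toward the benzylic CH2 (the only beta hydrogens) and delivers 21, where the route is rejoined.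

Step 16. What may go wrong: hydride delivery to the carbonyl may be slow, since it is flanked by the C5 methoxy group and deactivated by two oxygen donors. C3 may equilibrate too slowly relative to reduction, eroding enantio- and diastereoselectivity, or the benzylic alcohol may ionise. Fallback, by resolution with recycling: it sets out from 22. LiBH(s-Bu)3 in THF at −78 °C with AcOH quench should give racemic 23 by 1,4-reduction. Preparative chromatography on an amylose tris(3,5-dimethylphenylcarbamate) phase should separate 25 from (S)-3-{2,2-dimethyl-8-[(triisopropylsilyl)oxy]-2H-chromen-6-yl}-5-methoxy-7-[(triisopropylsilyl)oxy]chroman-4-one F3, which is racemised back to 23 with catalytic DBU in toluene and recycled. The route is rejoined at 25.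

Step 12. What may go wrong: the aqueous base may cleave the C7 silyl ether and open the pyranone ring of 6, or 16 may protodeboronate. Fallback, by base-free Negishi coupling: it sets out from 15 (with 6 as partner). n-BuLi in THF at −78 °C should give {3,4-bis[(tert-butyldimethylsilyl)oxy]-5-(3-methylbut-2-en-1-yl)phenyl}lithium F4 by bromine–lithium exchange; both silyloxy groups are meta or para to the metal, so no silyl migration is possible. ZnCl2 should convert it into {3,4-bis[(tert-butyldimethylsilyl)oxy]-5-(3-methylbut-2-en-1-yl)phenyl}zinc chloride F5, and coupling with 6 under Pd(OAc)2/SPhos in THF at rt should give 17, where the route is rejoined.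

Further compounds
F1 | step 14 | 7-hydroxy-3-[8-hydroxy-2,2-dimethyl-3-(phenylselanyl)chroman-6-yl]-5-methoxy-4H-chromen-4-one (racemic) | COc1cc(O)cc2occ(-c3cc(O)c4OC(C)(C)C([Se]c5ccccc5)Cc4c3)c(=O)c12
F2 | step 14 | 7-hydroxy-3-[8-hydroxy-2,2-dimethyl-3-(phenylseleninyl)chroman-6-yl]-5-methoxy-4H-chromen-4-one (selenoxide of F1) | COc1cc(O)cc2occ(-c3cc(O)c4OC(C)(C)C([Se](=O)c5ccccc5)Cc4c3)c(=O)c12
F3 | step 16 | (S)-3-{2,2-dimethyl-8-[(triisopropylsilyl)oxy]-2H-chromen-6-yl}-5-methoxy-7-[(triisopropylsilyl)oxy]chroman-4-one | COc1cc(O[Si](C(C)C)(C(C)C)C(C)C)cc2c1C(=O)[C@@H](c1cc(O[Si](C(C)C)(C(C)C)C(C)C)c3c(c1)C=CC(C)(C)O3)CO2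
F4 | step 12 | {3,4-bis[(tert-butyldimethylsilyl)oxy]-5-(3-methylbut-2-en-1-yl)phenyl}lithium | CC(C)=CCc1cc([Li])cc(O[Si](C)(C)C(C)(C)C)c1O[Si](C)(C)C(C)(C)C
F5 | step 12 | {3,4-bis[(tert-butyldimethylsilyl)oxy]-5-(3-methylbut-2-en-1-yl)phenyl}zinc chloride | CC(C)=CCc1cc([Zn]Cl)cc(O[Si](C)(C)C(C)(C)C)c1O[Si](C)(C)C(C)(C)C
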